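## Retrosynthetic overview

1. Ring A (C4a, C5, C6, C7, C8, C8a) carries oxygen on C5, C7 and C8a and carbon on C4a, C6 and C8, so it is a cyclised triketide. It is cut at C4a–C5 and C7–C8 into a C5–C6–C7 unit that already bears the C6 prenyl (2-prenylmalonyl dichloride 21) and the silyl dienol ether 15 of a (2S)-dihydropyranone, which supplies ring C, C8 and the C8 prenyl.
2. Pyranone 14 comes from cyclodehydration (O1–C8a bond) of hydroxy diketone 13, made by prenylation at the methyl terminus of 11. Diketone 11 comes from a catalytic asymmetric vinylogous aldol addition (C2–C3 bond, sets C2) of aldehyde 7 to the symmetrical diene 9 of acetylacetone. The prenyl group is added after the aldol step because a bis-silyl dienol ether of the unsymmetrical prenylated diketone could not be formed regioselectively.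
3. Aldehyde 7 comes from resorcinol by MOM protection and two directed ortho-lithiations (prenylation, then formylation); 21 comes from dimethyl malonate and prenyl bromide.
4. Ring order: ring B is bought, ring C is closed in step 7, ring A is built last in step 12; acidic methanolysis of the two MOM ethers ends the route.

Key step: step 12

Ar = 2,4-bis(methoxymethoxy)-3-(3-methylbut-2-enyl)phenyl throughout.
Remark: the enol double bond of 10 and the exocyclic double bond of 15 are expected as geometric mixtures and are written without geometry; both isomers lead to the same product.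
Remark: the sense of induction in step 5 is taken from the usual behaviour of BINOL–titanium catalysts with aryl aldehydes; it is to be confirmed on 11 by Mosher ester analysis, and the antipodal ligand is used should it prove opposite.

## Route

Step 1
Reactants: 1 resorcinol
Product: 2 1,3-bis(methoxymethoxy)benzene
Conditions: MOMCl (2.5 equiv), iPr2NEt (3 equiv), CH2Cl2, 0 °C to rt
Reagents that add atoms: chloromethyl methyl ether, COCCl
Why: Williamson-type O-alkylation of both phenols by the reactive α-chloro ether (MOM protection); the MOM groups also direct the two lithiations that follow.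

Step 2
Reactants: 2 1,3-bis(methoxymethoxy)benzene; 3 prenyl bromide
Product: 5 1,3-bis(methoxymethoxy)-2-(3-methylbut-2-enyl)benzene, via aryllithium 4 (not isolated)
Conditions: n-BuLi (1.1 equiv), THF, 0 °C to rt; CuBr·SMe2 (10 mol %), then 3, −20 °C to rt
Reagents that add atoms: none
Why: Directed ortho-metalation at C2, the position flanked by both MOM ethers, followed by copper-catalysed allylic substitution, which should give the linear (SN2) prenyl arene.

Step 3
Reactants: 5 1,3-bis(methoxymethoxy)-2-(3-methylbut-2-enyl)benzene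
Product: 7 2,4-bis(methoxymethoxy)-3-(3-methylbut-2-enyl)benzaldehyde, via aryllithium 6 (not isolated)
Conditions: n-BuLi (1.2 equiv), TMEDA, THF, −20 to 0 °C; DMF, 0 °C to rt; H2O
Reagents that add atoms: N,N-dimethylformamide, CN(C)C=O
Why: Second directed ortho-metalation next to a MOM ether (C4 and C6 are equivalent) and Bouveault formylation of the aryllithium with DMF.

Step 4
Reactants: 8 acetylacetone
Product: 9 2,4-bis(trimethylsilyloxy)penta-1,3-diene
Conditions: TMSOTf (2.2 equiv), Et3N (2.5 equiv), Et2O, 0 °C to rt; filtration, distillation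
Reagents that add atoms: trimethylsilyl trifluoromethanesulfonate, C[Si](C)(C)OS(=O)(=O)C(F)(F)F
Why: Double soft enolisation and O-silylation of the symmetrical β-diketone gives the 1,3-bis(silyloxy)diene with no regiochemical ambiguity.

Step 5
Reactants: 7 2,4-bis(methoxymethoxy)-3-(3-methylbut-2-enyl)benzaldehyde; 9 2,4-bis(trimethylsilyloxy)penta-1,3-diene
Product: 11 (6S)-6-Ar-6-hydroxyhexane-2,4-dione, via bis-silyl aldol adduct 10 (not isolated)
Conditions: Ti(OiPr)4 (10 mol %), (S)-BINOL (10 mol %), 4 Å MS, THF, −78 °C to rt; then aq. citric acid, THF, 0 °C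
Reagents that add atoms: none
Why: Catalytic asymmetric vinylogous Mukaiyama aldol addition of the terminal diene carbon to the aldehyde, in which the (S)-BINOL–titanium complex should direct attack to the Si face and so set the (S)-carbinol (future C2); mild aqueous acid then removes both silyl groups without cyclodehydration.

Step 6
Reactants: 11 (6S)-6-Ar-6-hydroxyhexane-2,4-dione; 3 prenyl bromide
Product: 13 (1S)-1-Ar-1-hydroxy-9-methyldec-8-ene-3,5-dione, via trilithium salt 12 (not isolated)
Conditions: LiN(iPr)2 (3.3 equiv), THF, −78 to −20 °C; 3 (1.05 equiv), −78 to 0 °C; aq. NH4Cl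
Reagents that add atoms: none
Why: Polyanion alkylation of a β-diketone: once the alkoxide and the diketone enolate have formed, the third equivalent of base should deprotonate the methyl terminus (not the CH2 beside the alkoxide carbon), and this most basic carbanion is alkylated by prenyl bromide in an SN2 reaction that leaves the carbinol centre untouched.

Step 7
Reactants: 13 (1S)-1-Ar-1-hydroxy-9-methyldec-8-ene-3,5-dione
Product: 14 (2S)-2-Ar-6-(4-methylpent-3-enyl)-2,3-dihydro-4H-pyran-4-one
Conditions: p-TsOH·H2O (5 mol %), 4 Å MS, CH2Cl2, 0 °C to rt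
Reagents that add atoms: none
Why: Acid-catalysed cyclodehydration (hemiketal formation of the hydroxyl on the C5 ketone, then loss of water) closes ring C as a vinylogous ester; only the six-membered ring can form and the C–O bond at the stereocentre is not broken, so the (S) configuration becomes C2.

Step 8
Reactants: 14 (2S)-2-Ar-6-(4-methylpent-3-enyl)-2,3-dihydro-4H-pyran-4-one
Product: 15 (2S)-2-Ar-6-(4-methylpent-3-enylidene)-4-(trimethylsilyloxy)-3,6-dihydro-2H-pyran
Conditions: TMSOTf (1.3 equiv), Et3N (2.5 equiv), Et2O, −78 to 0 °C; pentane, filtration, concentration (no aqueous work-up)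
Reagents that add atoms: trimethylsilyl trifluoromethanesulfonate, C[Si](C)(C)OS(=O)(=O)C(F)(F)F
Why: Soft enolisation of the vinylogous ester at the exocyclic γ-CH2, the usual way to dienol silanes of 6-alkyl-2,3-dihydropyran-4-ones for vinylogous Mukaiyama reactions; excess amine keeps the medium non-acidic so the MOM ethers and C2 should be unaffected.

Step 9
Reactants: 16 dimethyl malonate; 3 prenyl bromide
Product: 18 dimethyl 2-(3-methylbut-2-enyl)malonate, via sodium enolate 17 (not isolated)
Conditions: NaH (1.0 equiv), 16 (2 equiv), THF, 0 °C; 3 (1.0 equiv), 0 °C to rt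
Reagents that add atoms: none
Why: Malonic ester alkylation (SN2 at the primary allylic bromide); excess malonate suppresses dialkylation.

Step 10
Reactants: 18 dimethyl 2-(3-methylbut-2-enyl)malonate
Product: 20 2-(3-methylbut-2-enyl)malonic acid, via dipotassium salt 19 (not isolated)
Conditions: KOH (2.5 equiv), MeOH–H2O, rt; then 1 M HCl to pH 2, 0 °C, immediate extraction
Reagents that add atoms: potassium hydroxide, [K+].[OH-]
Why: Saponification of both esters; cold, brief acidification avoids decarboxylation and acid-catalysed lactonisation onto the prenyl alkene.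

Step 11
Reactants: 20 2-(3-methylbut-2-enyl)malonic acid
Product: 21 2-(3-methylbut-2-enyl)malonyl dichloride
Conditions: 1-chloro-N,N,2-trimethylprop-1-enylamine (2.1 equiv), CH2Cl2, 0 °C to rt; solution used directly
Reagents that add atoms: 1-chloro-N,N,2-trimethylprop-1-en-1-amine, CC(C)=C(Cl)N(C)C
Why: Acid chloride formation with an α-chloroenamine under neutral conditions, which releases an amide instead of HCl (no hydrochlorination of the prenyl alkene) and needs no base (no ketene formation).

Step 12
Reactants: 15 (2S)-2-Ar-6-(4-methylpent-3-enylidene)-4-(trimethylsilyloxy)-3,6-dihydro-2H-pyran; 21 2-(3-methylbut-2-enyl)malonyl dichloride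
Product: 24 (2S)-2-Ar-5,7-dihydroxy-6,8-bis(3-methylbut-2-enyl)-2,3-dihydro-4H-chromen-4-one, via acid chloride 22 (not isolated), via cyclic triketone 23 (not isolated)
Conditions: 21 (1.1 equiv), 2,6-di-tert-butyl-4-methylpyridine (2.5 equiv), CH2Cl2 (0.01 M), −78 °C, slow addition of 15; then to rt; pH 7 buffer
Reagents that add atoms: none
Why: Proposed new method: the exocyclic γ-carbon of the 1-silyloxy-3-alkoxydiene in 15 (future C8) should attack one acid chloride of 21, because attack there leaves a cation stabilised by both O1 and the silyloxy group, and chloride then removes Me3Si to give vinylogous ester 22 (C7–C8 bond). In 22 the ring α-carbon (future C4a), still the β-carbon of the O1 enol ether and more nucleophilic once the acidic C8–H has enolised, should attack the second acid chloride, either directly or after loss of HCl to an acylketene whose dienylketene enol form can close by 6π electrocyclisation; this forms C4a–C5 and triketone 23, which tautomerises irreversibly to phloroglucinol 24. The closest known reactions are the uncatalysed γ-C-acylation of 1,3-bis(silyloxy)dienes by acid chlorides, their [3+3] cyclocondensations with 1,3-dielectrophiles to phenols, the malonyl dichloride annulation of silyl enol ethers to 4-hydroxypyranones and Claisen-type cyclisations of triketo acid derivatives to acylphloroglucinols. Ring A closes by a 6-(enolendo)-exo-trig C-acylation (or the equivalent electrocyclisation) and is then locked by aromatisation. No stereocentre is created, since C6 and C8 are only transiently sp3 and become arene carbons, and C2 lies three and four bonds from the reacting carbons and is not touched. The step needs C- over O-acylation, γ before α attack and ring closure over oligomerisation: O4 could only close an eight-membered ring and O1 is a poorly nucleophilic vinylogous ester oxygen, high dilution with slow addition of 15 to 21 favours the intramolecular second acylation, and the hindered pyridine only scavenges HCl, so ketene formation from 21, retro-oxa-Michael opening of C2–O1 and HCl damage to the MOM ethers and prenyl groups should all be avoided.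

Step 13
Reactants: 24 (2S)-2-Ar-5,7-dihydroxy-6,8-bis(3-methylbut-2-enyl)-2,3-dihydro-4H-chromen-4-one
Product: 25 (2S)-2-[2,4-dihydroxy-3-(3-methylbut-2-enyl)phenyl]-5,7-dihydroxy-6,8-bis(3-methylbut-2-enyl)-2,3-dihydro-4H-chromen-4-one
Conditions: 3 M aq. HCl, MeOH, 45 °C, monitored and stopped at full conversion
Reagents that add atoms: none
Why: Acid-catalysed methanolysis (transacetalisation) of the two aryl MOM ethers under mild conditions that should spare the prenyl groups; acid is used because base would open ring C by retro-oxa-Michael reaction and racemise C2.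

## Compound list

1 | resorcinol | Oc1cccc(O)c1 | starting material
2 | 1,3-bis(methoxymethoxy)benzene | COCOc1cccc(OCOC)c1 | intermediate
3 | prenyl bromide (1-bromo-3-methylbut-2-ene) | CC(C)=CCBr | starting material
4 | [2,6-bis(methoxymethoxy)phenyl]lithium | [Li]c1c(OCOC)cccc1OCOC | intermediate (not isolated)
5 | 1,3-bis(methoxymethoxy)-2-(3-methylbut-2-enyl)benzene | CC(C)=CCc1c(OCOC)cccc1OCOC | intermediate
6 | [2,4-bis(methoxymethoxy)-3-(3-methylbut-2-enyl)phenyl]lithium | [Li]c1ccc(OCOC)c(CC=C(C)C)c1OCOC | intermediate (not isolated)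
7 | 2,4-bis(methoxymethoxy)-3-(3-methylbut-2-enyl)benzaldehyde | O=Cc1ccc(OCOC)c(CC=C(C)C)c1OCOC | intermediate
8 | acetylacetone (pentane-2,4-dione) | CC(=O)CC(C)=O | starting material
9 | 2,4-bis(trimethylsilyloxy)penta-1,3-diene | C=C(O[Si](C)(C)C)C=C(C)O[Si](C)(C)C | intermediate
10 | (6S)-6-Ar-2,6-bis(trimethylsilyloxy)hex-2-en-4-one | CC(O[Si](C)(C)C)=CC(=O)C[C@H](O[Si](C)(C)C)c1ccc(OCOC)c(CC=C(C)C)c1OCOC | intermediate (not isolated)
11 | (6S)-6-Ar-6-hydroxyhexane-2,4-dione | CC(=O)CC(=O)C[C@H](O)c1ccc(OCOC)c(CC=C(C)C)c1OCOC | intermediate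
12 | trilithium salt of 11 (alkoxide, enolate and terminal carbanion) | [Li+].[Li+].[Li+].C=C([O-])C=C([O-])C[C@H]([O-])c1ccc(OCOC)c(CC=C(C)C)c1OCOC | intermediate (not isolated)
13 | (1S)-1-Ar-1-hydroxy-9-methyldec-8-ene-3,5-dione | CC(C)=CCCC(=O)CC(=O)C[C@H](O)c1ccc(OCOC)c(CC=C(C)C)c1OCOC | intermediate
14 | (2S)-2-Ar-6-(4-methylpent-3-enyl)-2,3-dihydro-4H-pyran-4-one | CC(C)=CCc1c(OCOC)ccc([C@@H]2CC(=O)C=C(CCC=C(C)C)O2)c1OCOC | intermediate
15 | (2S)-2-Ar-6-(4-methylpent-3-enylidene)-4-(trimethylsilyloxy)-3,6-dihydro-2H-pyran | CC(C)=CCc1c(OCOC)ccc([C@@H]2CC(O[Si](C)(C)C)=CC(=CCC=C(C)C)O2)c1OCOC | intermediate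
16 | dimethyl malonate | COC(=O)CC(=O)OC | starting material
17 | sodium enolate of dimethyl malonate | [Na+].COC(=O)[CH-]C(=O)OC | intermediate (not isolated)
18 | dimethyl 2-(3-methylbut-2-enyl)malonate | COC(=O)C(CC=C(C)C)C(=O)OC | intermediate
19 | dipotassium 2-(3-methylbut-2-enyl)malonate | [K+].[K+].CC(C)=CCC(C(=O)[O-])C(=O)[O-] | intermediate (not isolated)
20 | 2-(3-methylbut-2-enyl)malonic acid | CC(C)=CCC(C(=O)O)C(=O)O | intermediate
21 | 2-(3-methylbut-2-enyl)malonyl dichloride | CC(C)=CCC(C(=O)Cl)C(=O)Cl | intermediate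
22 | 7-methyl-2-(3-methylbut-2-enyl)-3-oxo-4-[(2S)-2-Ar-4-oxo-2,3-dihydro-4H-pyran-6-yl]oct-6-enoyl chloride | CC(C)=CCc1c(OCOC)ccc([C@@H]2CC(=O)C=C(C(CC=C(C)C)C(=O)C(CC=C(C)C)C(=O)Cl)O2)c1OCOC | intermediate (not isolated)
23 | (2S)-2-Ar-6,8-bis(3-methylbut-2-enyl)-2,3-dihydro-4H-chromene-4,5,7(6H,8H)-trione | CC(C)=CCc1c(OCOC)ccc([C@@H]2CC(=O)C3=C(O2)C(CC=C(C)C)C(=O)C(CC=C(C)C)C3=O)c1OCOC | intermediate (not isolated)
24 | (2S)-2-Ar-5,7-dihydroxy-6,8-bis(3-methylbut-2-enyl)-2,3-dihydro-4H-chromen-4-one | CC(C)=CCc1c(OCOC)ccc([C@@H]2CC(=O)c3c(O)c(CC=C(C)C)c(O)c(CC=C(C)C)c3O2)c1OCOC | intermediate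
25 | (2S)-2-[2,4-dihydroxy-3-(3-methylbut-2-enyl)phenyl]-5,7-dihydroxy-6,8-bis(3-methylbut-2-enyl)-2,3-dihydro-4H-chromen-4-one | CC(C)=CCc1c(O)ccc([C@@H]2CC(=O)c3c(O)c(CC=C(C)C)c(O)c(CC=C(C)C)c3O2)c1O | target

## Step count and risks

Total step count: 13. Longest linear sequence: 9 steps (1, 2, 3, 5, 6, 7, 8, 12, 13).

**Step 12 (most likely to fail).** The annulation may stall after the first acylation, or be diverted into intermolecular bis-acylation and oligomerisation, or into cycloaddition of a ketene formed from the dichloride. The fallback separates the two bond formations into known reactions; it sets out from 15 and 18 and returns at 24.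
- Diester 18 is half-saponified (KOH, 1.0 equiv, MeOH, 0 °C) to 2-(methoxycarbonyl)-5-methylhex-4-enoic acid F1.
- The α-chloroenamine of step 11 converts F1 into methyl 2-(chlorocarbonyl)-5-methylhex-4-enoate F2.
- Uncatalysed γ-C-acylation of dienol ether 15 with F2 (CH2Cl2, −78 °C to rt), a known reaction of silyl dienol ethers with acid chlorides, should give keto ester methyl 7-methyl-2-(3-methylbut-2-enyl)-3-oxo-4-[(2S)-2-Ar-4-oxo-2,3-dihydro-4H-pyran-6-yl]oct-6-enoate F3, which can be purified.
- Dieckmann-type Claisen cyclisation of F3 (NaOMe, MeOH, 0 °C to rt) then closes C4a–C5 and, after aromatisation, gives 24. The competing aldol mode would need a bridged ring, and the polyanion formed at the acidic side-chain positions should shield C3 from deprotonation. The enantiomeric purity of 24 is checked after this step.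

**Step 8.** Enolisation may occur toward C3 instead of the exocyclic CH2, giving an endocyclic 2H-pyran enol silane that would acylate at the wrong carbon and could erode C2 by reversible electrocyclic ring opening. The fallback fixes the exocyclic enol ether by construction; it sets out from 7 and returns at 24.
- The aldol conditions of step 5, applied to 7 and 1-methoxy-1,3-bis(trimethylsilyloxy)buta-1,3-diene F4 with mild acid work-up, give methyl (5S)-5-Ar-5-hydroxy-3-oxopentanoate F5.
- K2CO3 in MeOH lactonises F5 to (6S)-6-Ar-oxane-2,4-dione F6.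
- TBSCl and Et3N convert F6 into (6S)-6-Ar-4-(tert-butyldimethylsilyloxy)-5,6-dihydro-2H-pyran-2-one F7.
- Takai–Utimoto alkylidenation of the lactone carbonyl of F7 with 1,1-dibromo-4-methylpent-3-ene F8 (from LiCHBr2 and 3), Zn, TiCl4, TMEDA and PbCl2 (cat.) in THF gives (2S)-2-Ar-4-(tert-butyldimethylsilyloxy)-6-(4-methylpent-3-enylidene)-3,6-dihydro-2H-pyran F9.
- F9 replaces 15 in step 12 and gives 24.

**Step 5.** Facial selectivity may be low, because the aldehyde is electron-rich and slow and its ortho MOM oxygen can chelate titanium. The fallback is a racemic synthesis with resolution; it sets out from 8, 3 and 7 and returns at 14.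
- The dianion of acetylacetone 8 (NaH, then n-BuLi, THF, 0 °C) is alkylated at its terminal carbon with 3 to give 8-methylnon-7-ene-2,4-dione F10.
- The dianion of F10 (LiN(iPr)2, 2.2 equiv; deprotonation at the methyl terminus) adds to aldehyde 7 to give racemic 1-Ar-1-hydroxy-9-methyldec-8-ene-3,5-dione F11.
- The conditions of step 7 convert F11 into racemic 2-Ar-6-(4-methylpent-3-enyl)-2,3-dihydro-4H-pyran-4-one F12.
- Preparative chromatography of F12 on a chiral stationary phase delivers the (S)-enantiomer, which is 14.

## Further compounds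

F1 | step 12 | 2-(methoxycarbonyl)-5-methylhex-4-enoic acid | COC(=O)C(CC=C(C)C)C(=O)O
F2 | step 12 | methyl 2-(chlorocarbonyl)-5-methylhex-4-enoate | COC(=O)C(CC=C(C)C)C(=O)Cl
F3 | step 12 | methyl 7-methyl-2-(3-methylbut-2-enyl)-3-oxo-4-[(2S)-2-Ar-4-oxo-2,3-dihydro-4H-pyran-6-yl]oct-6-enoate | CC(C)=CCc1c(OCOC)ccc([C@@H]2CC(=O)C=C(C(CC=C(C)C)C(=O)C(CC=C(C)C)C(=O)OC)O2)c1OCOC
F4 | step 8 | 1-methoxy-1,3-bis(trimethylsilyloxy)buta-1,3-diene | COC(O[Si](C)(C)C)=CC(=C)O[Si](C)(C)C
F5 | step 8 | methyl (5S)-5-Ar-5-hydroxy-3-oxopentanoate | COC(=O)CC(=O)C[C@H](O)c1ccc(OCOC)c(CC=C(C)C)c1OCOC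
F6 | step 8 | (6S)-6-Ar-oxane-2,4-dione | CC(C)=CCc1c(OCOC)ccc([C@@H]2CC(=O)CC(=O)O2)c1OCOC
F7 | step 8 | (6S)-6-Ar-4-(tert-butyldimethylsilyloxy)-5,6-dihydro-2H-pyran-2-one | CC(C)=CCc1c(OCOC)ccc([C@@H]2CC(O[Si](C)(C)C(C)(C)C)=CC(=O)O2)c1OCOC
F8 | step 8 | 1,1-dibromo-4-methylpent-3-ene | BrC(Br)CC=C(C)C
F9 | step 8 | (2S)-2-Ar-4-(tert-butyldimethylsilyloxy)-6-(4-methylpent-3-enylidene)-3,6-dihydro-2H-pyran | CC(C)=CCc1c(OCOC)ccc([C@@H]2CC(O[Si](C)(C)C(C)(C)C)=CC(=CCC=C(C)C)O2)c1OCOC
F10 | step 5 | 8-methylnon-7-ene-2,4-dione | CC(C)=CCCC(=O)CC(C)=O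
F11 | step 5 | racemic 1-Ar-1-hydroxy-9-methyldec-8-ene-3,5-dione | CC(C)=CCCC(=O)CC(=O)CC(O)c1ccc(OCOC)c(CC=C(C)C)c1OCOC
F12 | step 5 | racemic 2-Ar-6-(4-methylpent-3-enyl)-2,3-dihydro-4H-pyran-4-one | CC(C)=CCc1c(OCOC)ccc(C2CC(=O)C=C(CCC=C(C)C)O2)c1OCOC
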